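The numbers in the tables come from a simulation on assumed constants; the scatter is artificial.

The constants of the steps are hidden, so this flask, with D and E charged as in dawn and spring but Q as in dusk, has to be read from the earlier runs.

in all of them: D 0.24 mM

| flask | Q | E | remark | time |
|---|---|---|---|---|
| dawn | 0.56 M | 0.35 mM | run made earlier |  |
| spring | 0.88 M | 0.35 mM | run made earlier |  |
| dusk | 0.40 M | 0.17 mM | run made earlier |  |
| flask | 0.40 M | 0.35 mM |  | 4.0 d |

- dawn (time / d: X / %, L / %, Q / %): 0.250: 59.5, 8.3, 26.6; 0.417: 77.0, 8.6, 11.1; 0.625: 84.6, 11.6, 3.3; 1.25: 89.6, 11.3, 0.1; 2.08: 90.0, 11.8, 0; 3.00: 88.8, 8.9, 0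
- spring (time / d: X / %, L / %, Q / %): 0.208: 52.7, 7.7, 31.3; 0.625: 83.8, 10.3, 3.6; 1.04: 87.0, 10.9, 1.5; 1.67: 88.5, 12.6, 0; 2.50: 88.2, 11.1, 0; 3.00: 89.2, 9.9, 0
- dusk (time / d: X / %, L / %, Q / %): 0.250: 61.1, 26.4, 11.2; 0.500: 71.1, 27.0, 2.6; 0.833: 71.9, 28.1, 1.3; 1.67: 72.9, 29.3, 0.1; 3.00: 73.0, 28.4, 0

(standard deviation of a reading: 1 percentage point)

- ratio of X to L at 20 min
- ratio of X to L at 6.0 h
- ratio of X to L at 4.0 d

- steps under discussion: Q <-> J; Q + D -> D + L; D + J -> D + X; D + E <-> Z

Dawn and spring differ in Q, and the flask has less Q than either, so their late readings serve as a working bracket for its final X/L, an estimate and not a proven bound. Dawn pooled gives 8.39 from above, spring pooled 7.91 from below, and both together 8.14, the value this reckoning commits to for 4.0 d. For 6.0 h the dawn reading at that time gives 7.17; for 20 min no run has a reading, the earliest coming later.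

If D catches J as fast as Q feeds it, X follows that feed while L follows Q times free D, written x, so L/X goes with x. In dusk, E is below D, so x is at least 0.0700 mM, and L/X reads 0.395. Scaling by the pooled ratio puts x in dawn at 0.0217 mM, which gives a binding constant K = Z/(D·E) of 76.2 mM⁻¹. Putting K back into dusk and holding it at that estimate gives x at most 0.102 mM; going round once more at the same K gives at least 0.0878 mM. The middle is 0.0948 mM, so the slope s, L/X per unit of free D, is 4.17 mM⁻¹.

The forecast gives 1.6, 7.1 and 8.1, holding that “The ratios barely depend on Q charge”; its last value lies inside the bracket.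

The flask gives 1.34, 7.41 and 8.15; the last also lies inside the bracket, while the first is below the forecast.

    Q ⇌ J (K = 1.00, k = 0.280 h⁻¹)
    Q + D → D + L (k = 1100 L mol⁻¹ h⁻¹)
    D + J → D + X (k = 35000 L mol⁻¹ h⁻¹)
    D + E ⇌ Z, settled at all times (K = 70000 L mol⁻¹)

At 4.00 d the flask holds D at 9.68 % of its charge and Z at 90.3 %. With that D, s gives X/L of 10.3, above the 8.15 found. A neighbouring flask charged with 9.6 × 10⁻⁴ M of D and the same E has x of about 0.610 mM, so s gives X/L of 0.393. That neighbour gives X/L of 0.407 at 4.00 d, with X at 28.9 % and L at 71.1 %.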